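**Plan**

- Retrosynthesis: cut first the C4–aryl bond to the acylphloroglucinol ring (Friedel–Crafts), then C3–C4 and O1–C2 of the pyran ring together (formal [4+2]), and last the aryl–acyl bond of the ketone.
- Enabling feature: in ring A the unit O1–C8a=C4a–C4 is a latent o-quinone methide. C4 is ortho to O1 and para to the 7-oxygen, so it can serve first as a salicylaldehyde carbon, then as the electrophilic end of a methoxy o-quinone methide (heterodiene O1=C8a–C4a=C4), then as a stabilised flavan-4-yl cation. C2–C3 is a styrene.
- Forward: C-acylation of phloroglucinol; ring C built in one step from a salicylaldehyde, trimethyl orthoformate and 4-acetoxystyrene; the 4-methoxy helper exchanged for the acylphloroglucinol; acetate, then benzyl, removed.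
- Stereochemistry: C2 (S) comes from a chiral Brønsted acid in the cycloaddition. C4 (R) comes by 1,3-induction from C2 in the Friedel–Crafts step (axial attack, trans to the 2-aryl group). The C4 centre of the cycloadduct is only a relay and is erased on ionisation.
- The acetate on the styrene is chosen to keep the C2–O1 bond from ionising in the two acidic steps.

Key step: step 2

Assumption: one enantiomer of the catalyst is taken to leave open the face of the heterodiene that leads to the (2S,4S) adduct; the sense of induction is to be established on the first run.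

Remark: the four starting materials and trimethyl orthoformate are taken as catalogue chemicals.

**Route**

Step 1
Reactants: 1 phloroglucinol (benzene-1,3,5-triol); 2 9-phenylnonanoic acid
Product: 3 9-phenyl-1-(2,4,6-trihydroxyphenyl)nonan-1-one
Conditions: BF3·OEt2 (neat, as solvent and promoter), 85 °C; then aq NaOAc
Reagents that add atoms: none
Why: BF3-mediated Friedel–Crafts C-acylation of a phenol with a free carboxylic acid (Nencki-type reaction) should acylate the symmetrical, strongly nucleophilic phloroglucinol once, because the 2-hydroxyaryl ketone formed is deactivated as its boron chelate; no stereocenter is involved.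

Step 2
Reactants: 4 4-(benzyloxy)-2-hydroxybenzaldehyde; 5 4-ethenylphenyl acetate (4-acetoxystyrene)
Product: 8 4-[(2S,4S)-7-(benzyloxy)-4-methoxy-3,4-dihydro-2H-chromen-2-yl]phenyl acetate, via dimethyl acetal 6 (not isolated), via methoxy o-quinone methide 7 (not isolated)
Conditions: HC(OMe)3 (1.5 equiv), 3,3'-bis(2,4,6-triisopropylphenyl)-1,1'-binaphthyl-2,2'-diyl N-(trifluoromethylsulfonyl)phosphoramide (C51H57F3NO5PS, 5 mol%, the enantiomer that delivers the (2S,4S) adduct), PhMe, 25 °C; then 5 (2 equiv), −30 °C → 0 °C; Et3N quench
Reagents that add atoms: trimethyl orthoformate, COC(OC)OC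
Why: Proposed new method: the acid converts 4 into acetal 6 and then, by loss of methanol, into the (E)-methoxy o-quinone methide 7, which sits in the catalyst pocket as its O-protonated form (a 2-hydroxyaryl methoxycarbenium ion whose phenol O–H is hydrogen-bonded to the chiral phosphoramide anion); the CH2 terminus of 5 adds to the methide carbon (future C4) and the ring A oxygen closes on the benzylic carbon (future C2) in a concerted but asynchronous inverse-electron-demand hetero-Diels–Alder reaction, so that C3–C4 and O1–C2 form in one operation. The closest known reaction types are the acid-catalysed [4+2] cycloaddition of alkoxy o-quinone methides, generated from salicylaldehydes and an orthoformate, with alkenes (racemic) and the chiral N-triflylphosphoramide-catalysed [4+2] cycloaddition of aryl-substituted o-quinone methides with styrenes; what is new is enantiocontrol on the alkoxy-substituted heterodiene. Ring C is closed by the cycloaddition itself, which in its stepwise limit is intermolecular C–C bond formation followed by 6-exo-trig capture of the aryl-stabilised cation by the phenolic oxygen. C4 is set by the face of 7 that the 3,3'-aryl groups of the catalyst leave open, and C2 follows from C4 through the endo transition state (styrene aryl under ring A), which should give the 2,4-cis adduct and thus 2S. The step needs Markovnikov regiochemistry, endo selectivity and face selectivity: the first is secured by the polarity of the partners (electrophilic methide carbon para to the 7-benzyloxy group, nucleophilic CH2 of the styrene), and the acetoxy group on 5 keeps the benzylic cation short-lived, which favours the concerted endo path, suppresses cationic oligomerisation and stops the product from re-ionising at C2. The methoxy group at C4 is the helper that carries the aldehyde oxidation level into the adduct and leaves again in step 3.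

Step 3
Reactants: 8 4-[(2S,4S)-7-(benzyloxy)-4-methoxy-3,4-dihydro-2H-chromen-2-yl]phenyl acetate; 3 9-phenyl-1-(2,4,6-trihydroxyphenyl)nonan-1-one
Product: 9 4-[(2S,4R)-7-(benzyloxy)-4-[2,4,6-trihydroxy-3-(9-phenylnonanoyl)phenyl]-3,4-dihydro-2H-chromen-2-yl]phenyl acetate
Conditions: 3 (3 equiv), BF3·OEt2 (20 mol%), THF/CH2Cl2 (1:4), −20 °C → 0 °C; aq NaHCO3
Reagents that add atoms: none
Why: Friedel–Crafts alkylation by an SN1 path, well known for 4-oxygenated flavans and phloroglucinol-type rings: loss of methanol gives the flavan-4-yl cation stabilised by O1 (ortho) and the 7-benzyloxy group (para), and one of the two equivalent free CH positions of 3 attacks it axially on the half-chair in which the 2-aryl group is equatorial, so the new aryl group should end up trans to the C2 aryl group (4R) whichever C4 epimer of 8 is used, while the acetate keeps C2–O1 from ionising.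

Step 4
Reactants: 9 4-[(2S,4R)-7-(benzyloxy)-4-[2,4,6-trihydroxy-3-(9-phenylnonanoyl)phenyl]-3,4-dihydro-2H-chromen-2-yl]phenyl acetate
Product: 10 1-{3-[(2S,4R)-7-(benzyloxy)-2-(4-hydroxyphenyl)-3,4-dihydro-2H-chromen-4-yl]-2,4,6-trihydroxyphenyl}-9-phenylnonan-1-one
Conditions: K2CO3 (0.2 equiv), degassed MeOH, 0 °C; then aq NH4Cl
Reagents that add atoms: none
Why: Base-catalysed transesterification (Zemplén-type methanolysis) of an aryl acetate is fast at 0 °C, whereas the hindered, hydrogen-bonded aryl ketone and both stereocenters should stay untouched.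

Step 5
Reactants: 10 1-{3-[(2S,4R)-7-(benzyloxy)-2-(4-hydroxyphenyl)-3,4-dihydro-2H-chromen-4-yl]-2,4,6-trihydroxyphenyl}-9-phenylnonan-1-one
Product: 11 (+)-myristinin D, 9-phenyl-1-{2,4,6-trihydroxy-3-[(2S,4R)-7-hydroxy-2-(4-hydroxyphenyl)-3,4-dihydro-2H-chromen-4-yl]phenyl}nonan-1-one
Conditions: H2 (1 atm), Pd/C (10 wt%), EtOAc/MeOH, 25 °C
Reagents that add atoms: none
Why: Catalytic hydrogenolysis cleaves the primary benzyl aryl ether much faster than the cyclic secondary benzylic C2–O1 bond or the chelated aryl ketone, so the target should be released under neutral conditions without change at C2 or C4.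

**Compound list**

1 | phloroglucinol (benzene-1,3,5-triol) | Oc1cc(O)cc(O)c1 | starting material
2 | 9-phenylnonanoic acid | OC(=O)CCCCCCCCc1ccccc1 | starting material
3 | 9-phenyl-1-(2,4,6-trihydroxyphenyl)nonan-1-one | O=C(CCCCCCCCc1ccccc1)c1c(O)cc(O)cc1O | intermediate
4 | 4-(benzyloxy)-2-hydroxybenzaldehyde | O=Cc1ccc(OCc2ccccc2)cc1O | starting material
5 | 4-ethenylphenyl acetate (4-acetoxystyrene) | CC(=O)Oc1ccc(C=C)cc1 | starting material
6 | 5-(benzyloxy)-2-(dimethoxymethyl)phenol | COC(OC)c1ccc(OCc2ccccc2)cc1O | intermediate
7 | (6E)-3-(benzyloxy)-6-(methoxymethylidene)cyclohexa-2,4-dien-1-one | CO/C=C1\C=CC(OCc2ccccc2)=CC1=O | intermediate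
8 | 4-[(2S,4S)-7-(benzyloxy)-4-methoxy-3,4-dihydro-2H-chromen-2-yl]phenyl acetate | CO[C@H]1C[C@@H](c2ccc(OC(C)=O)cc2)Oc2cc(OCc3ccccc3)ccc21 | intermediate
9 | 4-[(2S,4R)-7-(benzyloxy)-4-[2,4,6-trihydroxy-3-(9-phenylnonanoyl)phenyl]-3,4-dihydro-2H-chromen-2-yl]phenyl acetate | O=C(CCCCCCCCc1ccccc1)c1c(O)cc(O)c([C@@H]2C[C@@H](c3ccc(OC(C)=O)cc3)Oc3cc(OCc4ccccc4)ccc32)c1O | intermediate
10 | 1-{3-[(2S,4R)-7-(benzyloxy)-2-(4-hydroxyphenyl)-3,4-dihydro-2H-chromen-4-yl]-2,4,6-trihydroxyphenyl}-9-phenylnonan-1-one | O=C(CCCCCCCCc1ccccc1)c1c(O)cc(O)c([C@@H]2C[C@@H](c3ccc(O)cc3)Oc3cc(OCc4ccccc4)ccc32)c1O | intermediate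
11 | (+)-myristinin D | O=C(CCCCCCCCc1ccccc1)c1c(O)cc(O)c([C@@H]2C[C@@H](c3ccc(O)cc3)Oc3cc(O)ccc32)c1O | target

**Count**

Total step count: 5. Longest linear sequence: 4 steps (steps 2 to 5 from 4 and 5; equally steps 1, 3, 4 and 5 from 1 and 2).

**Steps most likely to fail**

Step 2. The catalyst may discriminate the faces of the ion-paired heterodiene poorly. A stepwise path may lose the endo preference, and the trans adduct would then carry the opposite C2 configuration. The adduct may also re-ionise at C4 and add to a second styrene. The fallback uses known chemistry, sets out from 4 and 5 and comes back at 8. The same three-component cycloaddition is run with an achiral Lewis acid (Sc(OTf)3, 5 mol%, HC(OMe)3, CH2Cl2, 0 °C), which is established for alkoxy o-quinone methides. It should give the racemic cis adduct, that is 8 together with its enantiomer 4-[(2R,4R)-7-(benzyloxy)-4-methoxy-3,4-dihydro-2H-chromen-2-yl]phenyl acetate F1. Preparative chromatography on a chiral stationary phase (supercritical CO2/MeOH) then separates 8 from F1, so that stereocontrol by catalysis is replaced by resolution.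

Step 3. Facial selectivity on the flavan-4-yl cation may be poor, and acid-mediated reversal (retro-Friedel–Crafts) may let the kinetic trans adduct drift toward a cis/trans mixture. Double alkylation of the nucleophile and elimination to the flav-3-ene are further risks. The fallback sets out from 8 and comes back at 9. Compound 8 is first converted with benzyl mercaptan (BnSH, BF3·OEt2 cat., CH2Cl2, −20 °C) into the storable C4 donor 4-[(2S,4R)-7-(benzyloxy)-4-(benzylsulfanyl)-3,4-dihydro-2H-chromen-2-yl]phenyl acetate F2. F2 is then activated with the thiophilic salt AgBF4 (THF, −20 °C) in the presence of excess 3. This is the established way to join flavan C4 to phloroglucinol-type rings that carry free phenols. The cation is released by silver at low temperature instead of by acid equilibration of an ether, so the kinetic trans product should be kept.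

Step 4. Once the 4'-phenoxide is formed, base may open the pyran ring through a para-quinone methide, which would epimerise C2, and the polyphenolate may be oxidised by air. The fallback changes the protecting group so that no base is needed after the coupling; it sets out from 5 and comes back at 11. Methanolysis of 5 (K2CO3 cat., MeOH, 0 °C) gives 4-ethenylphenol F3. F3 is acylated at once (ClCO2Bn, pyridine, CH2Cl2, 0 °C) to benzyl 4-ethenylphenyl carbonate F4, which is as electron-poor as the acetate. F4 takes the place of 5 in step 2 with 4 and should give benzyl 4-[(2S,4S)-7-(benzyloxy)-4-methoxy-3,4-dihydro-2H-chromen-2-yl]phenyl carbonate F5. F5 is coupled with 3 as in step 3 to benzyl 4-[(2S,4R)-7-(benzyloxy)-4-[2,4,6-trihydroxy-3-(9-phenylnonanoyl)phenyl]-3,4-dihydro-2H-chromen-2-yl]phenyl carbonate F6. One hydrogenolysis (H2, Pd/C, EtOAc/MeOH) then removes the benzyl ether and the benzyl carbonate together and gives 11 directly, so steps 4 and 5 merge.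

**Further compounds**

F1 | step 2 | 4-[(2R,4R)-7-(benzyloxy)-4-methoxy-3,4-dihydro-2H-chromen-2-yl]phenyl acetate | CO[C@@H]1C[C@H](c2ccc(OC(C)=O)cc2)Oc2cc(OCc3ccccc3)ccc21
F2 | step 3 | 4-[(2S,4R)-7-(benzyloxy)-4-(benzylsulfanyl)-3,4-dihydro-2H-chromen-2-yl]phenyl acetate | C(c1ccccc1)S[C@@H]1C[C@@H](c2ccc(OC(C)=O)cc2)Oc2cc(OCc3ccccc3)ccc21
F3 | step 4 | 4-ethenylphenol | C=Cc1ccc(O)cc1
F4 | step 4 | benzyl 4-ethenylphenyl carbonate | C=Cc1ccc(OC(=O)OCc2ccccc2)cc1
F5 | step 4 | benzyl 4-[(2S,4S)-7-(benzyloxy)-4-methoxy-3,4-dihydro-2H-chromen-2-yl]phenyl carbonate | CO[C@H]1C[C@@H](c2ccc(OC(=O)OCc3ccccc3)cc2)Oc2cc(OCc3ccccc3)ccc21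
F6 | step 4 | benzyl 4-[(2S,4R)-7-(benzyloxy)-4-[2,4,6-trihydroxy-3-(9-phenylnonanoyl)phenyl]-3,4-dihydro-2H-chromen-2-yl]phenyl carbonate | O=C(CCCCCCCCc1ccccc1)c1c(O)cc(O)c([C@@H]2C[C@@H](c3ccc(OC(=O)OCc4ccccc4)cc3)Oc3cc(OCc4ccccc4)ccc32)c1O
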